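**Plan**
- Retrosynthesis: the benzylic ethers and the trichloroethyl ester of the sulfate come off first. Then C2–C3 of flavanone ring C is cut to an α-(flavon-8-yl)-α-diazoketone. Then the ring A aryl–C4 bond is cut (aryllithium plus Weinreb amide), and last flavone C8–CH2 (Claisen shift), back to apigenin.
- Enabling feature: flavanone C2 is a benzylic ether carbon (O1–C2H–aryl) lying 1,6 to C3, and C3 carries one aryl group (flavone C8) and one acyl group (C4), the pattern of a donor/acceptor carbene. C2 is therefore carried as the OCH2 of a 4-(benzyloxy)benzyl ether on ring A and C3 as a diazo carbon.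
- Forward: the three flavone rings come intact from apigenin. C8 is allylated by Claisen shift, the allyl group is cut down to an acetic acid unit (lactone, then Weinreb amide), and the fully etherified ring A is joined as an aryllithium. O7 is then sulfurylated, diazo transfer follows, pyranone ring C is closed by C–H insertion, and one hydrogenolysis unmasks everything.
- Stereochemistry: C2 (R) comes from a chiral dirhodium carboxylate that selects one enantiotopic benzylic C–H. C3 (S) comes from equilibration to the trans isomer relative to C2.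

Key step: step 12

Remark 1: Rh2(S-PTTL)4 (dirhodium tetrakis[N-phthaloyl-(S)-tert-leucinate], divalent rhodium) is assumed to deliver 2R; if the first run shows the opposite sense, the mirror-image catalyst Rh2(R-PTTL)4 is used unchanged otherwise.
Remark 2: the target is drawn as the free aryl hydrogen sulfate; such acids desulfate on standing, so the last step isolates the ammonium salt and releases the acid by brief cold contact with an acidic resin.

**Route**

Step 1
Reactants: 1 apigenin; 2 allyl bromide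
Product: 3 7-(allyloxy)-5-hydroxy-2-(4-hydroxyphenyl)-4H-chromen-4-one
Conditions: K2CO3 (1.1 equiv), DMF, 0 °C → rt
Reagents that add atoms: none
Why: Williamson etherification is directed to O7 because the 7-OH, para to the pyranone carbonyl, is the most acidic phenol of apigenin, while the chelated 5-OH and the less acidic 4'-OH should stay largely untouched with one equivalent of base and halide.

Step 2
Reactants: 3 7-(allyloxy)-5-hydroxy-2-(4-hydroxyphenyl)-4H-chromen-4-one
Product: 4 7-(allyloxy)-5-(benzyloxy)-2-[4-(benzyloxy)phenyl]-4H-chromen-4-one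
Conditions: BnBr (3 equiv), K2CO3, n-Bu4NI (cat.), DMF, 70 °C
Reagents that add atoms: benzyl bromide (first molecule), BrCc1ccccc1; benzyl bromide (second molecule), BrCc1ccccc1
Why: Williamson etherification under forcing conditions caps the 4'-OH and the hydrogen-bonded 5-OH as benzyl ethers (two molecules of benzyl bromide are taken up), which removes chelation at O5 before the rearrangement and leaves the allyl ether intact.

Step 3
Reactants: 4 7-(allyloxy)-5-(benzyloxy)-2-[4-(benzyloxy)phenyl]-4H-chromen-4-one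
Product: 5 8-allyl-5-(benzyloxy)-2-[4-(benzyloxy)phenyl]-7-hydroxy-4H-chromen-4-one
Conditions: PhNEt2, 200 °C, sealed tube, Ar
Reagents that add atoms: none
Why: Aromatic Claisen rearrangement ([3,3]-sigmatropic shift, then tautomerisation) moves the allyl group from O7 to C8, favoured over C6 by the bond fixation of a 7-oxygenated chromone whose O5 is alkylated, and releases the 7-OH as the only free phenol.

Step 4
Reactants: 5 8-allyl-5-(benzyloxy)-2-[4-(benzyloxy)phenyl]-7-hydroxy-4H-chromen-4-one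
Product: 8 5-(benzyloxy)-2-[4-(benzyloxy)phenyl]-8-hydroxy-8,9-dihydro-4H-furo[2,3-h]chromen-4-one (lactol), via vicinal diol 6 (not isolated), via open hydroxy aldehyde 7 (not isolated)
Conditions: OsO4 (cat.), NaIO4, 2,6-lutidine, dioxane–H2O, rt
Reagents that add atoms: osmium tetroxide, O=[Os](=O)(=O)=O; sodium periodate, [Na+].[O-]I(=O)(=O)=O; water, O
Why: Lemieux–Johnson cleavage dihydroxylates the terminal alkene (the most electron-rich and least hindered C=C) and splits the diol to the arylacetaldehyde, which the neighbouring 7-OH traps as the five-membered lactol, while 2,6-lutidine keeps the medium non-acidic so that the lactol should not dehydrate to a benzofuran.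

Step 5
Reactants: 8 5-(benzyloxy)-2-[4-(benzyloxy)phenyl]-8-hydroxy-8,9-dihydro-4H-furo[2,3-h]chromen-4-one
Product: 9 5-(benzyloxy)-2-[4-(benzyloxy)phenyl]-4H-furo[2,3-h]chromene-4,8(9H)-dione (lactone)
Conditions: n-Pr4N[RuO4] (cat.), NMO, 4 Å MS, CH2Cl2, rt
Reagents that add atoms: none
Why: Ley–Griffith oxidation of a lactol to its lactone runs under neutral conditions that spare the benzyl ethers and the chromone and avoid acid-promoted dehydration.

Step 6
Reactants: 9 5-(benzyloxy)-2-[4-(benzyloxy)phenyl]-4H-furo[2,3-h]chromene-4,8(9H)-dione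
Product: 10 2-{5-(benzyloxy)-2-[4-(benzyloxy)phenyl]-7-hydroxy-4-oxo-4H-chromen-8-yl}-N-methoxy-N-methylacetamide
Conditions: MeNH(OMe)·HCl, AlMe3, CH2Cl2, 0 °C → rt; aq potassium sodium tartrate work-up
Reagents that add atoms: N,O-dimethylhydroxylamine hydrochloride, CNOC.Cl
Why: Weinreb aminolysis by the dimethylaluminium amide opens the activated aryl-ester lactone to the N-methoxy-N-methylamide and frees O7 again as the single phenol.

Step 7
Reactants: 11 phloroglucinol; 12 4-(benzyloxy)benzyl chloride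
Product: 13 1,3,5-tris{[4-(benzyloxy)benzyl]oxy}benzene
Conditions: 12 (3.3 equiv), K2CO3 (4 equiv), n-Bu4NI (cat.), DMF, 40 °C
Reagents that add atoms: 4-(benzyloxy)benzyl chloride (second molecule of 12), ClCc1ccc(OCc2ccccc2)cc1; 4-(benzyloxy)benzyl chloride (third molecule of 12), ClCc1ccc(OCc2ccccc2)cc1
Why: Threefold Williamson O-alkylation, in which each of the three phenoxides of phloroglucinol displaces chloride from one molecule of 12 (three molecules of 12 are consumed per molecule of 11, and a dipolar aprotic solvent favours O- over C-alkylation), gives the symmetric tris ether whose benzylic OCH2 groups later supply C2 and its aryl ring.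

Step 8
Reactants: 13 1,3,5-tris{[4-(benzyloxy)benzyl]oxy}benzene
Product: 14 2-bromo-1,3,5-tris{[4-(benzyloxy)benzyl]oxy}benzene
Conditions: NBS (1.0 equiv), CH2Cl2, –20 → 0 °C
Reagents that add atoms: N-bromosuccinimide, O=C1CCC(=O)N1Br
Why: Electrophilic aromatic bromination occurs once at one of the three equivalent positions flanked by two alkoxy groups, far more activated than the monoalkoxy benzyl rings, and the first bromine hinders and deactivates the ring against a second.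

Step 9
Reactants: 10 2-{5-(benzyloxy)-2-[4-(benzyloxy)phenyl]-7-hydroxy-4-oxo-4H-chromen-8-yl}-N-methoxy-N-methylacetamide; 14 2-bromo-1,3,5-tris{[4-(benzyloxy)benzyl]oxy}benzene
Product: 16 2-{5-(benzyloxy)-2-[4-(benzyloxy)phenyl]-7-hydroxy-4-oxo-4H-chromen-8-yl}-1-(2,4,6-tris{[4-(benzyloxy)benzyl]oxy}phenyl)ethanone, via aryllithium 15 (not isolated)
Conditions: 14 (2.4 equiv), n-BuLi (2.3 equiv), THF, –78 °C; then 10, –78 → –30 °C; aq NH4Cl
Reagents that add atoms: none
Why: Bromine–lithium exchange gives the 2,6-dialkoxyaryllithium, whose first equivalent deprotonates the 7-OH (the 7-oxido chromone is a vinylogous carboxylate and so shields C4 and C2 from attack) and whose second adds to the Weinreb amide to give a chelated tetrahedral adduct that collapses to the ketone only on work-up (Weinreb ketone synthesis).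

Step 10
Reactants: 16 2-{5-(benzyloxy)-2-[4-(benzyloxy)phenyl]-7-hydroxy-4-oxo-4H-chromen-8-yl}-1-(2,4,6-tris{[4-(benzyloxy)benzyl]oxy}phenyl)ethanone
Product: 17 5-(benzyloxy)-2-[4-(benzyloxy)phenyl]-4-oxo-8-[2-oxo-2-(2,4,6-tris{[4-(benzyloxy)benzyl]oxy}phenyl)ethyl]-4H-chromen-7-yl 2,2,2-trichloroethyl sulfate
Conditions: Cl3CCH2OSO2Cl, Et3N, DMAP (cat.), THF, 0 °C → rt
Reagents that add atoms: 2,2,2-trichloroethyl chlorosulfate, ClS(=O)(=O)OCC(Cl)(Cl)Cl
Why: O-Sulfurylation of the acidic 7-phenol with the chlorosulfate under DMAP catalysis gives the aryl trichloroethyl sulfate diester, a masked sulfate with no activated C–H bond and no nucleophilic oxygen beside the future carbene carbon, while Et3N is too weak to enolise the ketone.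

Step 11
Reactants: 17 5-(benzyloxy)-2-[4-(benzyloxy)phenyl]-4-oxo-8-[2-oxo-2-(2,4,6-tris{[4-(benzyloxy)benzyl]oxy}phenyl)ethyl]-4H-chromen-7-yl 2,2,2-trichloroethyl sulfate
Product: 18 2-diazo-2-{5-(benzyloxy)-2-[4-(benzyloxy)phenyl]-4-oxo-7-[(2,2,2-trichloroethoxy)sulfonyloxy]-4H-chromen-8-yl}-1-(2,4,6-tris{[4-(benzyloxy)benzyl]oxy}phenyl)ethanone
Conditions: p-ABSA, DBU, MeCN–CH2Cl2, 0 °C
Reagents that add atoms: 4-acetamidobenzenesulfonyl azide, CC(=O)Nc1ccc(cc1)S(=O)(=O)N=[N+]=[N-]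
Why: Regitz diazo transfer, in which DBU enolises the benzylic ketone CH2, the enolate attacks the terminal nitrogen of the sulfonyl azide and the triazene fragments to the α-aryl-α-diazoketone and the sulfonamide.

Step 12
Reactants: 18 2-diazo-2-{5-(benzyloxy)-2-[4-(benzyloxy)phenyl]-4-oxo-7-[(2,2,2-trichloroethoxy)sulfonyloxy]-4H-chromen-8-yl}-1-(2,4,6-tris{[4-(benzyloxy)benzyl]oxy}phenyl)ethanone
Product: 20 (2R,3S)-5,7-bis{[4-(benzyloxy)benzyl]oxy}-2-[4-(benzyloxy)phenyl]-3-{5-(benzyloxy)-2-[4-(benzyloxy)phenyl]-4-oxo-7-[(2,2,2-trichloroethoxy)sulfonyloxy]-4H-chromen-8-yl}chroman-4-one, via cis C3-epimer 19 (not isolated)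
Conditions: Rh2(S-PTTL)4 (2 mol %), toluene, 0 °C, slow addition of 18 at high dilution; then Et3N, rt
Reagents that add atoms: none
Why: The dirhodium tetracarboxylate expels N2 from 18 to give an electrophilic aryl/acyl rhodium carbene at C3, which inserts through a concerted, hydride-shift-like three-centre transition state into a benzylic O–CH2 bond of an ortho 4-(benzyloxy)benzyl ether, a C–H bond made hydridic by both the ether oxygen and the para-alkoxyphenyl ring. The closest known reaction type is the chiral dirhodium-carboxylate-catalysed intramolecular C–H insertion of 2-alkoxyaryl α-diazoketones to chroman-4-ones, together with Rh2(S-PTTL)4-catalysed insertions of α-aryl-α-diazo carbonyl compounds. Pyranone ring C closes by 1,6-insertion, the new C2–C3 bond joining the carbene carbon to the ether carbon six atoms away. C2 is controlled by the catalyst, whose phthalimide-walled pocket selects one of the two enantiotopic benzylic hydrogens (the two ortho ethers are interchanged by rotation about the aryl–carbonyl bond, so either gives the same product); C3 is formed in the insertion but, being benzylic and α to the ketone, is then equilibrated by Et3N through the enol to the trans-diequatorial (2R,3S) isomer, so that any cis epimer 19 drains into 20. The step needs 1,6-insertion to win over five-membered closure, oxonium-ylide formation with Stevens shift and Wolff rearrangement: the only other group beside the carbene is the O7 sulfate diester with no activated C–H, the bulky catalyst and the donor/acceptor carbene favour the doubly activated C–H over the hindered ether oxygen, and a metal-bound carbene at 0 °C should not undergo Wolff rearrangement.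

Step 13
Reactants: 20 (2R,3S)-5,7-bis{[4-(benzyloxy)benzyl]oxy}-2-[4-(benzyloxy)phenyl]-3-{5-(benzyloxy)-2-[4-(benzyloxy)phenyl]-4-oxo-7-[(2,2,2-trichloroethoxy)sulfonyloxy]-4H-chromen-8-yl}chroman-4-one
Product: 21 CNP0271389.1, 8-[(2R,3S)-5,7-dihydroxy-2-(4-hydroxyphenyl)-4-oxochroman-3-yl]-5-hydroxy-2-(4-hydroxyphenyl)-4-oxo-4H-chromen-7-yl hydrogen sulfate
Conditions: 10% Pd/C, HCO2NH4, THF–MeOH, rt; then Dowex 50W (H+ form), 0 °C, freeze-drying
Reagents that add atoms: none
Why: Catalytic transfer hydrogenolysis should cleave the five O-benzyl bonds and then the two 4-hydroxybenzyl aryl ethers and reductively remove the trichloroethyl group to leave the aryl sulfate monoester without touching C2 or C3, and the cold acidic resin exchanges ammonium for a proton.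

**Compound list**
1 | apigenin | O=c1cc(-c2ccc(O)cc2)oc2cc(O)cc(O)c12 | starting material
2 | allyl bromide | C=CCBr | starting material
3 | 7-(allyloxy)-5-hydroxy-2-(4-hydroxyphenyl)-4H-chromen-4-one | O=c1cc(-c2ccc(O)cc2)oc2cc(OCC=C)cc(O)c12 | intermediate
4 | 7-(allyloxy)-5-(benzyloxy)-2-[4-(benzyloxy)phenyl]-4H-chromen-4-one | O=c1cc(-c2ccc(OCc3ccccc3)cc2)oc2cc(OCC=C)cc(OCc3ccccc3)c12 | intermediate
5 | 8-allyl-5-(benzyloxy)-2-[4-(benzyloxy)phenyl]-7-hydroxy-4H-chromen-4-one | O=c1cc(-c2ccc(OCc3ccccc3)cc2)oc2c(CC=C)c(O)cc(OCc3ccccc3)c12 | intermediate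
6 | 5-(benzyloxy)-2-[4-(benzyloxy)phenyl]-8-(2,3-dihydroxypropyl)-7-hydroxy-4H-chromen-4-one (vicinal diol, not isolated) | OCC(O)Cc1c(O)cc(OCc2ccccc2)c2c(=O)cc(-c3ccc(OCc4ccccc4)cc3)oc12 | intermediate
7 | {5-(benzyloxy)-2-[4-(benzyloxy)phenyl]-7-hydroxy-4-oxo-4H-chromen-8-yl}acetaldehyde (open form, not isolated) | O=CCc1c(O)cc(OCc2ccccc2)c2c(=O)cc(-c3ccc(OCc4ccccc4)cc3)oc12 | intermediate
8 | 5-(benzyloxy)-2-[4-(benzyloxy)phenyl]-8-hydroxy-8,9-dihydro-4H-furo[2,3-h]chromen-4-one (lactol, both C8 epimers) | OC1Cc2c(O1)cc(OCc3ccccc3)c3c(=O)cc(-c4ccc(OCc5ccccc5)cc4)oc23 | intermediate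
9 | 5-(benzyloxy)-2-[4-(benzyloxy)phenyl]-4H-furo[2,3-h]chromene-4,8(9H)-dione (lactone) | O=C1Cc2c(O1)cc(OCc3ccccc3)c3c(=O)cc(-c4ccc(OCc5ccccc5)cc4)oc23 | intermediate
10 | 2-{5-(benzyloxy)-2-[4-(benzyloxy)phenyl]-7-hydroxy-4-oxo-4H-chromen-8-yl}-N-methoxy-N-methylacetamide | CON(C)C(=O)Cc1c(O)cc(OCc2ccccc2)c2c(=O)cc(-c3ccc(OCc4ccccc4)cc3)oc12 | intermediate
11 | phloroglucinol | Oc1cc(O)cc(O)c1 | starting material
12 | 4-(benzyloxy)benzyl chloride | ClCc1ccc(OCc2ccccc2)cc1 | starting material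
13 | 1,3,5-tris{[4-(benzyloxy)benzyl]oxy}benzene | c1c(OCc2ccc(OCc3ccccc3)cc2)cc(OCc2ccc(OCc3ccccc3)cc2)cc1OCc1ccc(OCc2ccccc2)cc1 | intermediate
14 | 2-bromo-1,3,5-tris{[4-(benzyloxy)benzyl]oxy}benzene | Brc1c(OCc2ccc(OCc3ccccc3)cc2)cc(OCc2ccc(OCc3ccccc3)cc2)cc1OCc1ccc(OCc2ccccc2)cc1 | intermediate
15 | (2,4,6-tris{[4-(benzyloxy)benzyl]oxy}phenyl)lithium (not isolated) | [Li]c1c(OCc2ccc(OCc3ccccc3)cc2)cc(OCc2ccc(OCc3ccccc3)cc2)cc1OCc1ccc(OCc2ccccc2)cc1 | intermediate
16 | 2-{5-(benzyloxy)-2-[4-(benzyloxy)phenyl]-7-hydroxy-4-oxo-4H-chromen-8-yl}-1-(2,4,6-tris{[4-(benzyloxy)benzyl]oxy}phenyl)ethanone | O=C(Cc1c(O)cc(OCc2ccccc2)c2c(=O)cc(-c3ccc(OCc4ccccc4)cc3)oc12)c1c(OCc2ccc(OCc3ccccc3)cc2)cc(OCc2ccc(OCc3ccccc3)cc2)cc1OCc1ccc(OCc2ccccc2)cc1 | intermediate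
17 | 5-(benzyloxy)-2-[4-(benzyloxy)phenyl]-4-oxo-8-[2-oxo-2-(2,4,6-tris{[4-(benzyloxy)benzyl]oxy}phenyl)ethyl]-4H-chromen-7-yl 2,2,2-trichloroethyl sulfate | O=C(Cc1c(OS(=O)(=O)OCC(Cl)(Cl)Cl)cc(OCc2ccccc2)c2c(=O)cc(-c3ccc(OCc4ccccc4)cc3)oc12)c1c(OCc2ccc(OCc3ccccc3)cc2)cc(OCc2ccc(OCc3ccccc3)cc2)cc1OCc1ccc(OCc2ccccc2)cc1 | intermediate
18 | 2-diazo-2-{5-(benzyloxy)-2-[4-(benzyloxy)phenyl]-4-oxo-7-[(2,2,2-trichloroethoxy)sulfonyloxy]-4H-chromen-8-yl}-1-(2,4,6-tris{[4-(benzyloxy)benzyl]oxy}phenyl)ethanone | [N-]=[N+]=C(C(=O)c1c(OCc2ccc(OCc3ccccc3)cc2)cc(OCc2ccc(OCc3ccccc3)cc2)cc1OCc1ccc(OCc2ccccc2)cc1)c1c(OS(=O)(=O)OCC(Cl)(Cl)Cl)cc(OCc2ccccc2)c2c(=O)cc(-c3ccc(OCc4ccccc4)cc3)oc12 | intermediate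
19 | (2R,3R)-cis C3-epimer of 20 (not isolated) | O=C1c2c(OCc3ccc(OCc4ccccc4)cc3)cc(OCc3ccc(OCc4ccccc4)cc3)cc2O[C@@H](c2ccc(OCc3ccccc3)cc2)[C@H]1c1c(OS(=O)(=O)OCC(Cl)(Cl)Cl)cc(OCc2ccccc2)c2c(=O)cc(-c3ccc(OCc4ccccc4)cc3)oc12 | intermediate
20 | (2R,3S)-5,7-bis{[4-(benzyloxy)benzyl]oxy}-2-[4-(benzyloxy)phenyl]-3-{5-(benzyloxy)-2-[4-(benzyloxy)phenyl]-4-oxo-7-[(2,2,2-trichloroethoxy)sulfonyloxy]-4H-chromen-8-yl}chroman-4-one | O=C1c2c(OCc3ccc(OCc4ccccc4)cc3)cc(OCc3ccc(OCc4ccccc4)cc3)cc2O[C@@H](c2ccc(OCc3ccccc3)cc2)[C@@H]1c1c(OS(=O)(=O)OCC(Cl)(Cl)Cl)cc(OCc2ccccc2)c2c(=O)cc(-c3ccc(OCc4ccccc4)cc3)oc12 | intermediate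
21 | CNP0271389.1, 8-[(2R,3S)-5,7-dihydroxy-2-(4-hydroxyphenyl)-4-oxochroman-3-yl]-5-hydroxy-2-(4-hydroxyphenyl)-4-oxo-4H-chromen-7-yl hydrogen sulfate | O=C1c2c(O)cc(O)cc2O[C@@H](c2ccc(O)cc2)[C@@H]1c1c(OS(=O)(=O)O)cc(O)c2c(=O)cc(-c3ccc(O)cc3)oc12 | target

**Count and risks**
Total step count: 13. Longest linear sequence: 11 steps (steps 1–6 and 9–13 from apigenin); steps 7 and 8 form the two-step ring A branch.

Most likely to fail, in this order:

1. Step 12. The carbene may be diverted into attack on the ortho ether oxygen (oxonium ylide, then 1,2-shift of the benzyl group to a benzofuranone) or into addition to the electron-rich benzyl ring. The catalyst may also discriminate the enantiotopic hydrogens poorly, or C2 may erode through retro-oxa-Michael ring opening while C3 equilibrates. Fallback: set out from 17. Chelation-controlled cleavage of one of the two ortho 4-(benzyloxy)benzyl ethers with MgBr2·OEt2 (toluene–Et2O, rt) should give the 2-hydroxyaryl ketone F1. Condensation with 4-(benzyloxy)benzaldehyde under pyrrolidinium acetate (EtOH–toluene, 60 °C) would pass through the α-aryl chalcone, which closes by oxa-Michael addition and settles as the racemic trans-2,3-diarylchromanone F2. Preparative chromatography on a chiral stationary phase then supplies the (2R,3S) enantiomer, which is 20, where the route is rejoined. Catalyst control of C2 is given up for a resolution, but the same ring is formed by classical condensation chemistry.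

2. Step 9. The aryllithium may attack the chromone at C4 or C2, enolise the amide, or deprotonate a benzylic ether position instead of adding to the amide carbonyl. Fallback: set out from 5. Sulfurylation of the 7-OH (Cl3CCH2OSO2Cl, Et3N, DMAP) should give the 8-allyl sulfate diester F3. OsO4/NaIO4 cleavage gives the arylacetaldehyde F4, and Pinnick oxidation (NaClO2, NaH2PO4, 2-methyl-2-butene) the arylacetic acid F5. Friedel–Crafts acylation of phloroglucinol 11 with F5 in BF3·OEt2 at 60 °C would give the 2,4,6-trihydroxyphenyl ketone F6. Threefold etherification with 12 (K2CO3, DMF) then leads to 17, where the route is rejoined. Ring A is here acylated as the free triphenol, so no organolithium meets the chromone.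

3. Step 11. DBU may remove HCl from the trichloroethyl ester (giving the dichlorovinyl ester) or trigger sulfuryl transfer, and diazo transfer onto the hindered ketone may be slow. Fallback: set out from 16. Silylation (TIPSOTf, 2,6-lutidine, CH2Cl2) should give the 7-O-triisopropylsilyl ketone F7, and diazo transfer (p-ABSA, DBU) then gives the silylated diazoketone F8 with no sulfate ester present. Treatment with n-Bu4NF in THF at –20 °C frees the 7-hydroxy diazoketone F9 as its phenoxide, which is sulfurylated in the same flask with Cl3CCH2OSO2Cl to give 18, where the route is rejoined. The sulfate diester then never meets DBU.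

**Further compounds**
F1 | step 12 | 5-(benzyloxy)-2-[4-(benzyloxy)phenyl]-8-[2-(2-hydroxy-4,6-bis{[4-(benzyloxy)benzyl]oxy}phenyl)-2-oxoethyl]-4-oxo-4H-chromen-7-yl 2,2,2-trichloroethyl sulfate | O=C(Cc1c(OS(=O)(=O)OCC(Cl)(Cl)Cl)cc(OCc2ccccc2)c2c(=O)cc(-c3ccc(OCc4ccccc4)cc3)oc12)c1c(O)cc(OCc2ccc(OCc3ccccc3)cc2)cc1OCc1ccc(OCc2ccccc2)cc1
F2 | step 12 | racemic trans form of 20, (2R,3S) and (2S,3R) together | O=C1c2c(OCc3ccc(OCc4ccccc4)cc3)cc(OCc3ccc(OCc4ccccc4)cc3)cc2O[C@@H](c2ccc(OCc3ccccc3)cc2)[C@@H]1c1c(OS(=O)(=O)OCC(Cl)(Cl)Cl)cc(OCc2ccccc2)c2c(=O)cc(-c3ccc(OCc4ccccc4)cc3)oc12.O=C1c2c(OCc3ccc(OCc4ccccc4)cc3)cc(OCc3ccc(OCc4ccccc4)cc3)cc2O[C@H](c2ccc(OCc3ccccc3)cc2)[C@H]1c1c(OS(=O)(=O)OCC(Cl)(Cl)Cl)cc(OCc2ccccc2)c2c(=O)cc(-c3ccc(OCc4ccccc4)cc3)oc12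
F3 | step 9 | 8-allyl-5-(benzyloxy)-2-[4-(benzyloxy)phenyl]-4-oxo-4H-chromen-7-yl 2,2,2-trichloroethyl sulfate | C=CCc1c(OS(=O)(=O)OCC(Cl)(Cl)Cl)cc(OCc2ccccc2)c2c(=O)cc(-c3ccc(OCc4ccccc4)cc3)oc12
F4 | step 9 | 5-(benzyloxy)-2-[4-(benzyloxy)phenyl]-4-oxo-8-(2-oxoethyl)-4H-chromen-7-yl 2,2,2-trichloroethyl sulfate | O=CCc1c(OS(=O)(=O)OCC(Cl)(Cl)Cl)cc(OCc2ccccc2)c2c(=O)cc(-c3ccc(OCc4ccccc4)cc3)oc12
F5 | step 9 | {5-(benzyloxy)-2-[4-(benzyloxy)phenyl]-4-oxo-7-[(2,2,2-trichloroethoxy)sulfonyloxy]-4H-chromen-8-yl}acetic acid | OC(=O)Cc1c(OS(=O)(=O)OCC(Cl)(Cl)Cl)cc(OCc2ccccc2)c2c(=O)cc(-c3ccc(OCc4ccccc4)cc3)oc12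
F6 | step 9 | 5-(benzyloxy)-2-[4-(benzyloxy)phenyl]-4-oxo-8-[2-oxo-2-(2,4,6-trihydroxyphenyl)ethyl]-4H-chromen-7-yl 2,2,2-trichloroethyl sulfate | O=C(Cc1c(OS(=O)(=O)OCC(Cl)(Cl)Cl)cc(OCc2ccccc2)c2c(=O)cc(-c3ccc(OCc4ccccc4)cc3)oc12)c1c(O)cc(O)cc1O
F7 | step 11 | 2-{5-(benzyloxy)-2-[4-(benzyloxy)phenyl]-4-oxo-7-[(triisopropylsilyl)oxy]-4H-chromen-8-yl}-1-(2,4,6-tris{[4-(benzyloxy)benzyl]oxy}phenyl)ethanone | O=C(Cc1c(O[Si](C(C)C)(C(C)C)C(C)C)cc(OCc2ccccc2)c2c(=O)cc(-c3ccc(OCc4ccccc4)cc3)oc12)c1c(OCc2ccc(OCc3ccccc3)cc2)cc(OCc2ccc(OCc3ccccc3)cc2)cc1OCc1ccc(OCc2ccccc2)cc1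
F8 | step 11 | 2-diazo-2-{5-(benzyloxy)-2-[4-(benzyloxy)phenyl]-4-oxo-7-[(triisopropylsilyl)oxy]-4H-chromen-8-yl}-1-(2,4,6-tris{[4-(benzyloxy)benzyl]oxy}phenyl)ethanone | [N-]=[N+]=C(C(=O)c1c(OCc2ccc(OCc3ccccc3)cc2)cc(OCc2ccc(OCc3ccccc3)cc2)cc1OCc1ccc(OCc2ccccc2)cc1)c1c(O[Si](C(C)C)(C(C)C)C(C)C)cc(OCc2ccccc2)c2c(=O)cc(-c3ccc(OCc4ccccc4)cc3)oc12
F9 | step 11 | 2-diazo-2-{5-(benzyloxy)-2-[4-(benzyloxy)phenyl]-7-hydroxy-4-oxo-4H-chromen-8-yl}-1-(2,4,6-tris{[4-(benzyloxy)benzyl]oxy}phenyl)ethanone | [N-]=[N+]=C(C(=O)c1c(OCc2ccc(OCc3ccccc3)cc2)cc(OCc2ccc(OCc3ccccc3)cc2)cc1OCc1ccc(OCc2ccccc2)cc1)c1c(O)cc(OCc2ccccc2)c2c(=O)cc(-c3ccc(OCc4ccccc4)cc3)oc12
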